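Compound numbers used throughout: **1** 5-bromovanillin; **2** 3-bromo-4,5-dihydroxybenzaldehyde; **3** its bis-MOM ether; **4** aryl formate (not isolated); **5** 3-bromo-4,5-bis(methoxymethoxy)phenol; **6** 1-bromo-2,3,5-tris(methoxymethoxy)benzene; **7** diisopropyl squarate; **8** ethylmagnesium bromide; **9** squarate 1,2-adduct (not isolated); **10** 3-ethyl-4-isopropoxycyclobutenedione; **11** aryllithium (not isolated); **12** 4-aryl-4-hydroxycyclobutenone; **13** vinylketene (not isolated); **14** dienone tautomer (not isolated); **15** naphthalene-1,4-diol; **16** isopropoxyquinone; **17** hydroxyquinone; **18** bromoquinone; **19** (S)-hydroxytrione; **20** hexa-MOM ether; **21** target.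

## Analysis of the target

Compound 21 is made of two naphthalene-derived bicycles joined by a single ether oxygen: rings A/B form a 1,4-naphthoquinone (C1–C4 in ring A, C5–C8 in ring B) and rings C/D a naphthalene-1,2,4(3H)-trione (C1'–C4' in ring C, C5'–C8' in ring D). Both arenes are fully substituted except at C6 and C6', with hydroxyls at C5, C7, C8 and C5', C7', C8'. The only stereocentre is C3', a fully substituted carbon carrying the ethyl group, the ether oxygen and the ring carbonyls C2' and C4'; it has the (S) configuration (O > C2' > C4' > ethyl), and since it stands alone only its absolute sense has to be controlled. The sensitive groups are the vicinal C1'/C2' dione (hydration, acyl shifts and ring contraction with base), the C2–O–C3' ether, which on the quinone side is a vinylogous ester and exchanges with oxygen nucleophiles, and six oxidisable phenols, four of them peri to carbonyls. The difficulties are the unsymmetrical placement of ethyl and oxygen on rings A and C relative to the lone oxygen at C5 and the oxygen pair at C7/C8, the hindered ether between a quaternary carbon and a tetrasubstituted alkene carbon, and a stereocentre whose two carbonyl neighbours look nearly alike. The strategy rests on the fact that both halves are the same skeleton at two oxidation levels: a 3-ethyl-2-oxy ring C1–C4 fused to a 5,7,8-trioxygenated arene, with the ethyl-bearing C3 next to C4, the carbonyl peri to the lone oxygen at C5. One regiodefined monomer, hydroxyquinone 17, can therefore serve twice.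

## Retrosynthetic reasoning

21 from 20. Only the six O–CH2 bonds of the methoxymethyl acetals are cut. The phenols are masked because they would quench the organolithium and interfere with every base-mediated step. The forward step has to hydrolyse six acetals without exchanging the quinonyl ether.

20 from 18 and 19. The ether is cut at O–C2 (the sp2 carbon of ring A), not at O–C3'. Substitution at a quaternary carbon flanked by two carbonyls is not available, whereas C2 of a quinone is a natural addition–elimination site. The cut gives convergence and lets the stereocentre be made on a monomer. The forward reaction must let the tertiary alkoxide of 19 displace the bromide of 18 faster than the α-ketol rearranges.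

18 and 19 from 17. For 19 the C3–O bond is cut: an electrophilic oxygen is delivered to C3 of the enol 17, and this is where the stereocentre is set. For 18 the C2–OH is exchanged for C2–Br. Both halves thus diverge from one compound at the latest possible point. The forward hydroxylation has to distinguish the two faces of a nearly symmetric enolate, which calls for a chiral metal chelate at O1/O2.

17 from 16 from 15. These are changes of oxidation level and of a spectator group only: hydrolysis of the vinylogous isopropyl ester and oxidation of the hydroquinone. The isopropoxy group is kept until here because it carries the regiochemical information through the annulation.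

15 from 12. The C4–C4a bond of ring A is cut, and ring A is traced back to a four-membered ring. Cutting here rather than at any arene bond means that the C2-oxygen/C3-ethyl pattern comes ready-made from a squaric acid derivative and that the new bond can only form at the one free ortho carbon of the aryl group. The forward reaction has to open the cyclobutenone to a vinylketene and close it onto the arene.

12 from 10 and 6 (through 11). The aryl–carbinol bond (future C1–C8a) is cut. The aryl anion adds to the one carbonyl of 10 that is not a vinylogous ester, which fixes the carbinol carbon next to the isopropoxy carbon and the future ketene carbon next to the ethyl carbon.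

10 from 7 and 8; 6 from 5, 3, 2 and 1. The ethyl group is introduced by 1,2-addition to the squarate and acid-induced loss of one isopropoxy group. The 1-bromo-2,3,5-trioxygenated benzene is taken from 1, whose bromine already sits where the lithium is needed; the aldehyde is turned into the third oxygen by oxidative aryl migration. Directed metalation of a 1,2,4-trioxygenated benzene would lithiate between two oxygens, the wrong position, so the bromide is needed.

## Alternatives that were turned down

Alternative 1: The four ring-fusion bonds of rings B and D (C4a–C5, C8a–C8, C4a'–C5', C8a'–C8') are cut, leaving the bis-dienophile ether A3, in which a bromobenzoquinone and a bromocyclohexenedione are already linked through the tertiary ether. In the forward step two equivalents of the oxygenated ketene-acetal diene A2 would add, and loss of HBr and methanol would give A1 with both arenes formed. In its favour, both polyoxygenated arenes appear in one late operation, no polyphenol has to be carried, and the bromine atoms give a handle on the orientation of each cycloaddition. Against it, orientation must hold twice on two electronically different dienophiles. A3 also carries the ether oxygen β to a ketone with an enolisable C2' methylene, so elimination of the quinonyloxy group threatens under the aromatisation conditions. C2' then still has to be oxidised to the carbonyl next to the stereocentre in the presence of free phenols, and the methyl ethers at C8 and C5' need a harsh final cleavage. Making A3 poses the same tertiary-ether problem as the chosen route, on a more fragile substrate. On convergence of arene construction this alternative is stronger. The chosen route offers in exchange a regiochemistry fixed by two independent controls, no late C–H oxidation and one monomer for both halves.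

Alternative 2: Ring C is cut between the stereocentre C3' and the aryl ketone carbon C4'. In the forward step a chiral N-heterocyclic carbene would turn the aldehyde of A5 into an acyl anion equivalent that adds to the tethered ethyl ketone, closing ring C and giving the tertiary carbinol A4. On the stereocentre this alternative is clearly stronger: intramolecular aldehyde–ketone benzoin closure to α-hydroxytetralones is a well-established catalytic asymmetric reaction, and the tertiary alkoxide of A4, with C1' masked as a ketal and C2' still a methylene, would be a sturdier nucleophile for the ether formation. Against it, it builds only the trione half, so the quinone half needs its own synthesis. A5 is a hexasubstituted benzene with two ortho carbon chains that has no short preparation. After ketal removal the tertiary oxygen is β to a ketone and prone to elimination toward the aromatic naphthoquinone, and the C2' methylene must still be oxidised late. The chosen strategy gives up the precedented stereocontrol and offers in its place a far shorter route in which one intermediate supplies both halves at the correct oxidation pattern.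

Alternative 3: Ring B is cut at C5–C6, C7–C8 and C8–C8a. In the forward step the aryl(methoxy)carbene complex A7 of Cr(CO)5 would combine with ethoxyacetylene and one CO ligand to give naphthol A6. In its favour, one step delivers all three ring B oxygens, each differently substituted (free OH at C8, ethoxy at C7, methoxy at C5), and the steric rule of the benzannulation places the alkoxy group next to the CO-derived carbon, so in principle its regiocontrol is as good as that of the chosen route. Against it, alkoxyacetylenes are poor partners that tend to react without CO insertion, and chromium is used stoichiometrically. A7 needs a pentasubstituted ethyl-trimethoxy aryl bromide that is itself a regiochemical problem. A6 also carries five alkyl ethers, so O2 has to be singled out and methyl ethers removed under conditions the dimer would not survive. The chosen route takes the differentiated C2-oxygen/C3-ethyl ring from a squarate and uses acid-labile acetals throughout.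

Key step: step 7

Remark on the chemistry: 21 is taken as the anhydrous tautomer drawn in the target SMILES; naphthazarin-type tautomers of rings A/B and a hydrate at C2' are equilibrium forms of the same compound and are not treated separately.

## Route

Step 1
Reactants: 1 5-bromovanillin (3-bromo-4-hydroxy-5-methoxybenzaldehyde)
Product: 2 3-bromo-4,5-dihydroxybenzaldehyde
Conditions: BBr3 (2.5 equiv), CH2Cl2, −78 °C → rt; H2O quench
Reagents that add atoms: none
Why: Lewis-acid cleavage of an aryl methyl ether; the neighbouring phenol is taken up as an aryl borate that hydrolyses on work-up, and the aldehyde is not affected at or below room temperature.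

Step 2
Reactants: 2 3-bromo-4,5-dihydroxybenzaldehyde
Product: 3 3-bromo-4,5-bis(methoxymethoxy)benzaldehyde
Conditions: MOMCl (3 equiv), i-Pr2NEt (4 equiv), CH2Cl2, 0 °C → rt
Reagents that add atoms: chloromethyl methyl ether (MOMCl), COCCl
Why: Williamson-type O-alkylation of both phenols; the acetals withstand organolithium reagents, heat and base and can later chelate lithium.

Step 3
Reactants: 3 3-bromo-4,5-bis(methoxymethoxy)benzaldehyde
Product: 5 3-bromo-4,5-bis(methoxymethoxy)phenol, via aryl formate 4 (not isolated)
Conditions: mCPBA (1.4 equiv), CH2Cl2, 0 °C → rt; aq. NaHCO3 wash; then K2CO3 (0.2 equiv), MeOH, rt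
Reagents that add atoms: 3-chloroperoxybenzoic acid (mCPBA), OOC(=O)c1cccc(Cl)c1
Why: Baeyer–Villiger (Dakin-type) oxidation; the aryl group, activated by the para acetal oxygen, migrates in preference to hydrogen, and the formate is removed by methanolysis.

Step 4
Reactants: 5 3-bromo-4,5-bis(methoxymethoxy)phenol
Product: 6 1-bromo-2,3,5-tris(methoxymethoxy)benzene
Conditions: MOMCl (1.5 equiv), i-Pr2NEt (2 equiv), CH2Cl2, 0 °C → rt
Reagents that add atoms: chloromethyl methyl ether (MOMCl), COCCl
Why: O-alkylation of the remaining phenol gives the aryl bromide with bromine ortho to one acetal and with one free ortho position.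

Step 5
Reactants: 7 diisopropyl squarate; 8 ethylmagnesium bromide
Product: 10 3-ethyl-4-isopropoxycyclobut-3-ene-1,2-dione, via squarate 1,2-adduct 9 (not isolated)
Conditions: EtMgBr (1.1 equiv), THF, −78 °C; aq. NH4Cl; then 12 M HCl (cat.), CH2Cl2, rt
Reagents that add atoms: none
Why: 1,2-addition of the Grignard reagent to one squarate carbonyl; acid then ionises the carbinol to an alkoxy-stabilised cyclobutenyl cation, water adds at the remote isopropoxy carbon, and loss of isopropanol gives the dione (the established squarate-to-alkylcyclobutenedione sequence).

Step 6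
Reactants: 6 1-bromo-2,3,5-tris(methoxymethoxy)benzene; 10 3-ethyl-4-isopropoxycyclobut-3-ene-1,2-dione
Product: 12 racemic 2-ethyl-4-hydroxy-3-isopropoxy-4-[2,3,5-tris(methoxymethoxy)phenyl]cyclobut-2-en-1-one, via aryllithium 11 (not isolated)
Conditions: n-BuLi (1.05 equiv), THF, −78 °C, 15 min; cannulation into 10 (1.0 equiv), THF, −78 °C; aq. NH4Cl at −78 °C
Reagents that add atoms: none
Why: Bromine–lithium exchange is faster than ortho-metalation at −78 °C, and the ortho acetal chelates lithium. The aryllithium adds 1,2 to the ketone-like carbonyl next to the isopropoxy carbon, because the other carbonyl is a vinylogous ester; the new carbinol centre is racemic and is lost in step 7.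

Step 7
Reactants: 12 racemic 2-ethyl-4-hydroxy-3-isopropoxy-4-[2,3,5-tris(methoxymethoxy)phenyl]cyclobut-2-en-1-one
Product: 15 3-ethyl-2-isopropoxy-5,7,8-tris(methoxymethoxy)naphthalene-1,4-diol, via vinylketene 13 (not isolated), via 4aH-dienone tautomer 14 (not isolated)
Conditions: p-xylene (degassed, dilute), 138 °C, argon
Reagents that add atoms: none
Why: Heating opens the cyclobutenone by conrotatory 4π cleavage of the bond between the carbonyl carbon and the carbinol carbon; the hydroxyl turns outward, as donor substituents do, so the aryl group ends cis to the ketene in 13. Counting one arene double bond, 13 is a hexatriene, and thermal disrotatory 6π electrocyclisation joins the ketene carbon to the free ortho carbon, forming C4–C4a and closing the six-membered ring A. Tautomerisation of dienone 14 restores the arene and gives 15, which makes the sequence irreversible. The closest known reaction type is the thermal rearrangement of 4-aryl-4-hydroxycyclobutenones to naphthohydroquinones (Moore rearrangement). No stereocentre remains, since the carbinol centre of 12 and the C4a centre of 14 both become sp2. The step needs regiocontrol, and the substrate secures it twice: the carbinol carbon (C1) already sits next to the isopropoxy carbon and the ketene carbon (C4) next to the ethyl carbon, and the aryl ring has only one unsubstituted ortho position, so C4 ends peri to the lone oxygen at C5. Inward rotation of the hydroxyl, which would let it capture the ketene as a furanone, is disfavoured by the donor preference for outward rotation. Neutral, oxygen-free conditions keep the acetals intact and protect 15 from premature oxidation.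

Step 8
Reactants: 15 3-ethyl-2-isopropoxy-5,7,8-tris(methoxymethoxy)naphthalene-1,4-diol
Product: 16 3-ethyl-2-isopropoxy-5,7,8-tris(methoxymethoxy)naphthalene-1,4-dione
Conditions: Ag2O (2 equiv), MgSO4, Et2O, rt
Reagents that add atoms: none
Why: Two-electron oxidation of an electron-rich hydroquinone to the quinone under neutral conditions that leave the acetals and the enol ether untouched.

Step 9
Reactants: 16 3-ethyl-2-isopropoxy-5,7,8-tris(methoxymethoxy)naphthalene-1,4-dione
Product: 17 3-ethyl-2-hydroxy-5,7,8-tris(methoxymethoxy)naphthalene-1,4-dione
Conditions: LiOH·H2O (3 equiv), THF/H2O (3:1), rt → 40 °C; then 1 M HCl to pH 4 at 0 °C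
Reagents that add atoms: lithium hydroxide, [Li+].[OH-]
Why: Saponification of a vinylogous ester by addition–elimination of hydroxide at C2; formation of the stabilised hydroxyquinone anion drives the exchange, and the acetals are stable to base.

Step 10
Reactants: 17 3-ethyl-2-hydroxy-5,7,8-tris(methoxymethoxy)naphthalene-1,4-dione
Product: 18 2-bromo-3-ethyl-5,7,8-tris(methoxymethoxy)naphthalene-1,4-dione
Conditions: (COBr)2 (1.5 equiv), DMF (0.2 equiv), 2,6-lutidine (1.2 equiv), CH2Cl2, 0 °C → rt
Reagents that add atoms: oxalyl bromide, O=C(Br)C(Br)=O
Why: Vilsmeier-type activation of the vinylogous acid at O2 and addition–elimination of bromide at C2, as in the conversion of 1,3-diones and 2-hydroxynaphthoquinones into β-halo enones. O4 is flanked by the ethyl group and the peri acetal, so the 1,4-quinone is expected, and lutidine takes up HBr to spare the acetals.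

Step 11
Reactants: 17 3-ethyl-2-hydroxy-5,7,8-tris(methoxymethoxy)naphthalene-1,4-dione
Product: 19 (3S)-3-ethyl-3-hydroxy-5,7,8-tris(methoxymethoxy)naphthalene-1,2,4(3H)-trione
Conditions: Cu(OTf)2 (10 mol %), (S,S)-t-Bu-box [2,2'-(propane-2,2-diyl)bis((4S)-4-tert-butyl-4,5-dihydrooxazole), 12 mol %], 2,6-lutidine (10 mol %), 4 Å MS, CH2Cl2; then 17 and (±)-trans-2-(phenylsulfonyl)-3-phenyloxaziridine (1.2 equiv), −20 °C; filtration through Florisil, no aqueous work-up
Reagents that add atoms: (±)-trans-2-(phenylsulfonyl)-3-phenyloxaziridine, O=S(=O)(N1OC1c1ccccc1)c1ccccc1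
Why: Proposed new method: the anion of 17 should bind divalent copper through O1 and O2 as a five-membered chelate, as 2-hydroxynaphthoquinones generally do with metal ions, which places C3 beside one oxazoline of the C2-symmetric ligand; its tert-butyl group screens one face of the planar enolate, the N-sulfonyloxaziridine transfers oxygen to the open face of C3, and the copper alkoxide is protonated by the next molecule of 17 so that the catalyst turns over; a quadrant model predicts the (S)-alcohol for the (S,S)-ligand, and the (R,R)-ligand is to be used if the sense proves opposite; the closest known reaction type is the chiral Lewis-acid-catalysed α-hydroxylation of β-keto esters and the hydroxylative dearomatisation of 2-naphthols with N-sulfonyloxaziridines, which has not been shown for 2-hydroxy-1,4-naphthoquinones.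

Step 12
Reactants: 18 2-bromo-3-ethyl-5,7,8-tris(methoxymethoxy)naphthalene-1,4-dione; 19 (3S)-3-ethyl-3-hydroxy-5,7,8-tris(methoxymethoxy)naphthalene-1,2,4(3H)-trione
Product: 20 (3S)-3-ethyl-3-{[3-ethyl-5,7,8-tris(methoxymethoxy)-1,4-dioxo-1,4-dihydronaphthalen-2-yl]oxy}-5,7,8-tris(methoxymethoxy)naphthalene-1,2,4(3H)-trione
Conditions: 18 (1.3 equiv), 19 (1.0 equiv), 4 Å MS, MeCN, −20 °C; Cs2CO3 (1.2 equiv) added last, −20 → 0 °C
Reagents that add atoms: none
Why: Addition–elimination of an alkoxide at C2 of a 2-halo-1,4-naphthoquinone, a known way to quinonyl ethers, including tertiary ones. The base is added to the premixed partners so that the alkoxide of 19 is trapped as it forms; the stereocentre is not a reacting atom and keeps its configuration.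

Step 13
Reactants: 20 hexa-MOM ether (name as in step 12)
Product: 21 (3S)-3-ethyl-3-[(3-ethyl-5,7,8-trihydroxy-1,4-dioxo-1,4-dihydronaphthalen-2-yl)oxy]-5,7,8-trihydroxynaphthalene-1,2,4(3H)-trione
Conditions: 3 M aq. HCl/THF (1:4), 40 °C, argon; azeotropic drying with toluene
Reagents that add atoms: none
Why: Acid hydrolysis of six aryl methoxymethyl acetals through oxocarbenium ions, with water as the only nucleophile. The quinonyl ether cannot be protonated at carbon and is shielded at C2 by the tertiary group and the ethyl substituent, and the α-ketol shift is blocked because the tertiary oxygen is etherified.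

## Compound list

1 | 5-bromovanillin (3-bromo-4-hydroxy-5-methoxybenzaldehyde) | COc1cc(C=O)cc(Br)c1O | starting material
2 | 3-bromo-4,5-dihydroxybenzaldehyde | O=Cc1cc(O)c(O)c(Br)c1 | intermediate
3 | 3-bromo-4,5-bis(methoxymethoxy)benzaldehyde | COCOc1cc(C=O)cc(Br)c1OCOC | intermediate
4 | 3-bromo-4,5-bis(methoxymethoxy)phenyl formate (not isolated) | COCOc1cc(OC=O)cc(Br)c1OCOC | intermediate
5 | 3-bromo-4,5-bis(methoxymethoxy)phenol | COCOc1cc(O)cc(Br)c1OCOC | intermediate
6 | 1-bromo-2,3,5-tris(methoxymethoxy)benzene | COCOc1cc(Br)c(OCOC)c(OCOC)c1 | intermediate
7 | diisopropyl squarate | CC(C)OC1=C(OC(C)C)C(=O)C1=O | starting material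
8 | ethylmagnesium bromide | CC[Mg]Br | starting material
9 | 4-ethyl-4-hydroxy-2,3-diisopropoxycyclobut-2-en-1-one (racemic, not isolated) | CCC1(O)C(OC(C)C)=C(OC(C)C)C1=O | intermediate
10 | 3-ethyl-4-isopropoxycyclobut-3-ene-1,2-dione | CCC1=C(OC(C)C)C(=O)C1=O | intermediate
11 | 2,3,5-tris(methoxymethoxy)phenyllithium (not isolated) | [Li]c1cc(OCOC)cc(OCOC)c1OCOC | intermediate
12 | racemic 2-ethyl-4-hydroxy-3-isopropoxy-4-[2,3,5-tris(methoxymethoxy)phenyl]cyclobut-2-en-1-one | CCC1=C(OC(C)C)C(O)(c2cc(OCOC)cc(OCOC)c2OCOC)C1=O | intermediate
13 | (3Z)-2-ethyl-4-hydroxy-3-isopropoxy-4-[2,3,5-tris(methoxymethoxy)phenyl]buta-1,3-dien-1-one (vinylketene, not isolated) | CCC(=C=O)/C(OC(C)C)=C(/O)c1cc(OCOC)cc(OCOC)c1OCOC | intermediate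
14 | 3-ethyl-1-hydroxy-2-isopropoxy-5,7,8-tris(methoxymethoxy)-4aH-naphthalen-4-one (racemic, not isolated) | CCC1=C(OC(C)C)C(O)=C2C(OCOC)=C(OCOC)C=C(OCOC)C2C1=O | intermediate
15 | 3-ethyl-2-isopropoxy-5,7,8-tris(methoxymethoxy)naphthalene-1,4-diol | CCc1c(OC(C)C)c(O)c2c(OCOC)c(OCOC)cc(OCOC)c2c1O | intermediate
16 | 3-ethyl-2-isopropoxy-5,7,8-tris(methoxymethoxy)naphthalene-1,4-dione | CCC1=C(OC(C)C)C(=O)c2c(OCOC)c(OCOC)cc(OCOC)c2C1=O | intermediate
17 | 3-ethyl-2-hydroxy-5,7,8-tris(methoxymethoxy)naphthalene-1,4-dione | CCC1=C(O)C(=O)c2c(OCOC)c(OCOC)cc(OCOC)c2C1=O | intermediate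
18 | 2-bromo-3-ethyl-5,7,8-tris(methoxymethoxy)naphthalene-1,4-dione | CCC1=C(Br)C(=O)c2c(OCOC)c(OCOC)cc(OCOC)c2C1=O | intermediate
19 | (3S)-3-ethyl-3-hydroxy-5,7,8-tris(methoxymethoxy)naphthalene-1,2,4(3H)-trione | O[C@]1(CC)C(=O)C(=O)c2c(OCOC)c(OCOC)cc(OCOC)c2C1=O | intermediate
20 | (3S)-3-ethyl-3-{[3-ethyl-5,7,8-tris(methoxymethoxy)-1,4-dioxo-1,4-dihydronaphthalen-2-yl]oxy}-5,7,8-tris(methoxymethoxy)naphthalene-1,2,4(3H)-trione | CCC1=C(O[C@]2(CC)C(=O)C(=O)c3c(OCOC)c(OCOC)cc(OCOC)c3C2=O)C(=O)c2c(OCOC)c(OCOC)cc(OCOC)c2C1=O | intermediate
21 | (3S)-3-ethyl-3-[(3-ethyl-5,7,8-trihydroxy-1,4-dioxo-1,4-dihydronaphthalen-2-yl)oxy]-5,7,8-trihydroxynaphthalene-1,2,4(3H)-trione | CCC1=C(O[C@]2(CC)C(=O)C(=O)c3c(O)c(O)cc(O)c3C2=O)C(=O)c2c(O)c(O)cc(O)c2C1=O | target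

## Step count and least certain steps

Total step count: 13. Longest linear sequence: 11 steps (steps 1–4, 6–9, 11 or 10, 12, 13).

**Step 11 (asymmetric hydroxylation).** The most likely failures are poor facial selectivity, because C3 lies outside the chelate ring and its two neighbours are both carbonyl carbons, and slow oxygen transfer to a strongly stabilised enolate. A Lewis-acid-induced acyl or ethyl shift of the α-ketol is a further danger. The fallback uses known chemistry. It sets out from 17: hydroxylation of the enol with dimethyldioxirane in acetone at −20 °C, a standard oxidation of 1,3-dicarbonyl enols, should give racemic 3-ethyl-3-hydroxy-5,7,8-tris(methoxymethoxy)naphthalene-1,2,4(3H)-trione F1. Preparative chromatography on a chiral stationary phase (amylose tris(3,5-dimethylphenylcarbamate)) then separates the (3S)-alcohol from the (3R)-enantiomer F2, and the route is rejoined at 19.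

**Step 7 (key step).** The most likely failure is interception of the ketene by the tertiary hydroxyl after inward rotation, leading to lactonisation instead of ring closure; thermal loss of an acetal and premature oxidation are lesser risks. The fallback sets out from 12: silylation with Me3SiCl and Et3N gives 2-ethyl-3-isopropoxy-4-[2,3,5-tris(methoxymethoxy)phenyl]-4-(trimethylsilyloxy)cyclobut-2-en-1-one F3, which has no free hydroxyl to trap the ketene. Thermolysis in p-xylene should give the monosilylated hydroquinone 3-ethyl-2-isopropoxy-5,7,8-tris(methoxymethoxy)-1-(trimethylsilyloxy)naphthalen-4-ol F4. Desilylation with Bu4NF followed by Ag2O rejoins the route at 16.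

**Step 12 (ether formation).** The alkoxide of 19 may rearrange (acyl shift with ring expansion or contraction, or ethyl shift) faster than it attacks the hindered C2 of 18, and any such shift also erodes the stereochemical integrity. The fallback sets out from 17: one-electron oxidation with PbO2 in CH2Cl2/AcOH gives a radical delocalised over O2 and C3, and the known dehydrodimerisation of 2-hydroxy-3-alkylnaphthoquinones through C3–O2 coupling should give the racemic hexa-MOM ether F5 directly. Chromatography on a chiral stationary phase separates it from the (3R)-enantiomer F6 and rejoins the route at 20.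

**Step 13 (global deprotection).** The acid needed for the two non-peri acetals (at C7 and C7') may bring about hydrolytic cleavage of the quinonyl ether or hydration and rearrangement of the trione. The fallback sets out from 17: the acetals are removed at the robust monomer stage (HCl, MeOH, 50 °C) to give 3-ethyl-2,5,7,8-tetrahydroxynaphthalene-1,4-dione F7. Protecting-group-free oxidative dehydrodimerisation (Ag2O or PbO2, buffered) should give the racemic target F8, and chromatography on a chiral stationary phase separates 21 from the (3R)-enantiomer F9. This path gives up catalytic stereocontrol and depends on the chemoselectivity of the oxidation, which is why it is held in reserve.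

## Further compounds

F1 | step 11 | racemic 3-ethyl-3-hydroxy-5,7,8-tris(methoxymethoxy)naphthalene-1,2,4(3H)-trione | CCC1(O)C(=O)C(=O)c2c(OCOC)c(OCOC)cc(OCOC)c2C1=O
F2 | step 11 | (3R)-3-ethyl-3-hydroxy-5,7,8-tris(methoxymethoxy)naphthalene-1,2,4(3H)-trione | O[C@@]1(CC)C(=O)C(=O)c2c(OCOC)c(OCOC)cc(OCOC)c2C1=O
F3 | step 7 | racemic 2-ethyl-3-isopropoxy-4-[2,3,5-tris(methoxymethoxy)phenyl]-4-(trimethylsilyloxy)cyclobut-2-en-1-one | CCC1=C(OC(C)C)C(O[Si](C)(C)C)(c2cc(OCOC)cc(OCOC)c2OCOC)C1=O
F4 | step 7 | 3-ethyl-2-isopropoxy-5,7,8-tris(methoxymethoxy)-1-(trimethylsilyloxy)naphthalen-4-ol | CCc1c(OC(C)C)c(O[Si](C)(C)C)c2c(OCOC)c(OCOC)cc(OCOC)c2c1O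
F5 | step 12 | racemic 3-ethyl-3-{[3-ethyl-5,7,8-tris(methoxymethoxy)-1,4-dioxo-1,4-dihydronaphthalen-2-yl]oxy}-5,7,8-tris(methoxymethoxy)naphthalene-1,2,4(3H)-trione | CCC1=C(OC2(CC)C(=O)C(=O)c3c(OCOC)c(OCOC)cc(OCOC)c3C2=O)C(=O)c2c(OCOC)c(OCOC)cc(OCOC)c2C1=O
F6 | step 12 | (3R)-enantiomer of 20 | CCC1=C(O[C@@]2(CC)C(=O)C(=O)c3c(OCOC)c(OCOC)cc(OCOC)c3C2=O)C(=O)c2c(OCOC)c(OCOC)cc(OCOC)c2C1=O
F7 | step 13 | 3-ethyl-2,5,7,8-tetrahydroxynaphthalene-1,4-dione | CCC1=C(O)C(=O)c2c(O)c(O)cc(O)c2C1=O
F8 | step 13 | racemic 3-ethyl-3-[(3-ethyl-5,7,8-trihydroxy-1,4-dioxo-1,4-dihydronaphthalen-2-yl)oxy]-5,7,8-trihydroxynaphthalene-1,2,4(3H)-trione | CCC1=C(OC2(CC)C(=O)C(=O)c3c(O)c(O)cc(O)c3C2=O)C(=O)c2c(O)c(O)cc(O)c2C1=O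
F9 | step 13 | (3R)-enantiomer of 21 | CCC1=C(O[C@@]2(CC)C(=O)C(=O)c3c(O)c(O)cc(O)c3C2=O)C(=O)c2c(O)c(O)cc(O)c2C1=O
A1 | alternative 1 | bis-annulated ether with 8-methoxy-5,7-dihydroxy ring B, 8'-methoxy-5',7'-dihydroxy ring D pattern as drawn and a C2' methylene | CCC1=C(O[C@]2(CC)CC(=O)c3c(OC)c(O)cc(O)c3C2=O)C(=O)c2c(OC)c(O)cc(O)c2C1=O
A2 | alternative 1 | 1,4-dimethoxy-1,3-bis(trimethylsilyloxy)buta-1,3-diene | COC=C(O[Si](C)(C)C)C=C(OC)O[Si](C)(C)C
A3 | alternative 1 | bis-dienophile ether linking a bromo-ethylbenzoquinone to a bromo-ethylcyclohexenedione | CCC1=C(O[C@]2(CC)CC(=O)C=C(Br)C2=O)C(=O)C=C(Br)C1=O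
A4 | alternative 2 | 2-ethyl-2-hydroxy-5,6,8-tris(methoxymethoxy)-1-tetralone 4-(ethylene ketal) | O[C@]1(CC)CC2(OCCO2)c2c(OCOC)c(OCOC)cc(OCOC)c2C1=O
A5 | alternative 2 | 3,4,6-tris(methoxymethoxy)-2-[2-(2-oxobutyl)-1,3-dioxolan-2-yl]benzaldehyde | CCC(=O)CC1(OCCO1)c1c(OCOC)c(OCOC)cc(OCOC)c1C=O
A6 | alternative 3 | 7-ethoxy-3-ethyl-1,2,4,5-tetramethoxynaphthalen-8-ol | CCc1c(OC)c2c(OC)cc(OCC)c(O)c2c(OC)c1OC
A7 | alternative 3 | pentacarbonyl[(3-ethyl-2,4,5-trimethoxyphenyl)(methoxy)methylidene]chromium | COC(=[Cr](=C=O)(=C=O)(=C=O)(=C=O)=C=O)c1c(OC)c(CC)c(OC)c(OC)c1
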